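**Plan**
- Cut C9–C11: a homofarnesyl copper reagent opens an 8α,9α-epoxide at C9. The trans C8–OH/C9–C11 pair on ring B is the retron; because the decalin is cis-fused (C5–H and C10–CH3 on the same face), ring B can take the chair in which C9–C11 and C8–O are trans-diaxial, which a trans-decalin cannot.
- Epoxide ← C8=C9 alkene ← ring-B enone of (S)-carvone: the carvone ring is ring B (C5–C10), its methyl is the C8 methyl, its carbonyl is C9, its stereocentre is C5.
- Ring A is closed last onto carvone: C10 is made quaternary by two α′-alkylations (allyl, then methyl); the C3–C4 bond is formed by hydrogen-atom-transfer radical cyclisation of the isopropenyl group onto a nitrile, which gives the C3 ketone and the C4 gem-dimethyl group together.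
- Stereochemistry: C5 from carvone; C10 by methylation anti to the isopropenyl group (methyl last, hence cis fusion); C8 by anti hydroxybromination and closure; C9 by inversion in the key step.
- Side chain: (2E,6E)-farnesol is homologated by one carbon (oxidation, Wittig, hydroboration, bromination); the alkene geometry is carried through.

Key step: step 14

Remark: the target as drawn has C5–H cis to the C10 methyl, i.e. a cis-fused decalin with (5S,8R,9R,10S) configuration; the route is built for this isomer.
Numbering: decalin positions C1–C10 as in the target (C3 carbonyl, C4 gem-dimethyl, C5/C10 ring fusion, C8 carbinol, C9 chain-bearing carbon, C11 first chain carbon); β is the face of the C10 methyl.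

**Step 1**
Reactants: 1 (S)-(+)-carvone
Product: 3 6-allylcarvone, via lithium dienolate 2 (not isolated)
Conditions: LiN(iPr)2, THF, −78 °C; allyl bromide, −78 → −20 °C
Reagents that add atoms: allyl bromide, C=CCBr
Why: Kinetic deprotonation of the cross-conjugated enone at the α′-methylene (future C10) and SN2 alkylation of the lithium dienolate (ketone enolate alkylation); the allyl group should enter mainly anti to the isopropenyl group, but this centre is made planar again in step 2.

**Step 2**
Reactants: 3 6-allylcarvone
Product: 5 6-allyl-6-methylcarvone, via lithium dienolate 4 (not isolated)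
Conditions: LiN(iPr)2, THF/DMPU, −78 °C; MeI, −78 → 0 °C
Reagents that add atoms: iodomethane, CI
Why: Second α′-alkylation of the fully substituted dienolate (substrate-controlled enolate alkylation): iodomethane should approach anti to the pseudoaxial C5 isopropenyl group, so the C10 methyl ends trans to it and the allyl arm cis, the arrangement that later gives the cis ring fusion.

**Step 3**
Reactants: 5 6-allyl-6-methylcarvone
Product: 7 primary alcohol, via alkyl(disiamyl)borane 6 (not isolated)
Conditions: bis(3-methylbutan-2-yl)borane (Sia2BH, from BH3·SMe2 and 2-methylbut-2-ene), THF, 0 °C; then Me3NO·2H2O, 60 °C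
Reagents that add atoms: trimethylamine N-oxide, C[N+](C)(C)[O-]
Why: Hydroboration–oxidation: the bulky dialkylborane should add anti-Markovnikov to the monosubstituted allyl alkene much faster than to the hindered 1,1-disubstituted isopropenyl alkene or the enone, and amine N-oxide oxidation of the C–B bond avoids the alkaline peroxide that would epoxidise the enone.

**Step 4**
Reactants: 7 primary alcohol
Product: 10 nitrile, via aldehyde 8 (not isolated), via aldimine 9 (not isolated)
Conditions: TEMPO (10 mol %), PhI(OAc)2, NH4OAc, MeCN/H2O, rt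
Reagents that add atoms: ammonium acetate, CC(=O)[O-].[NH4+]
Why: One-pot oxidation–imination–oxidation (nitroxyl/hypervalent iodine oxidation of the alcohol to the aldehyde, condensation with ammonia, dehydrogenation of the aldimine) should give the nitrile without touching the alkenes or the enone.

**Step 5**
Reactants: 10 nitrile
Product: 12 cis-fused enedione, via ketimine 11 (not isolated)
Conditions: Fe(acac)3 (0.5 equiv), PhSiH3, EtOH, 60 °C; then 1 M HCl, THF, rt
Reagents that add atoms: water, O
Why: Hydrogen-atom transfer from an iron hydride to the isopropenyl CH2 (Mukaiyama-type HAT) gives the tertiary C4 radical, which should close ring A by 6-exo-dig addition to the nitrile carbon C3 (radical cyclisation onto a nitrile), and hydrolysis of the resulting ketimine gives the C3 ketone next to the new gem-dimethyl carbon; the cis ring fusion follows from the cis relationship of the two arms on C10 and C5 that was set in step 2.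

**Step 6**
Reactants: 12 cis-fused enedione
Product: 13 C3 dioxolane enone
Conditions: (TMSOCH2)2, TMSOTf (cat.), CH2Cl2, −78 → −20 °C
Reagents that add atoms: 1,2-bis(trimethylsilyloxy)ethane, C[Si](C)(C)OCCO[Si](C)(C)C
Why: Acetalisation under silyl-transfer conditions should take place only at the saturated C3 ketone, because the C9 carbonyl is conjugated and flanked by the quaternary C10 and the C8 methyl.

**Step 7**
Reactants: 13 C3 dioxolane enone
Product: 15 enol triflate, via lithium enolate 14 (not isolated)
Conditions: LiBH(sBu)3 (L-Selectride), THF, −78 °C; then PhNTf2, −78 → 0 °C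
Reagents that add atoms: N-phenylbis(trifluoromethanesulfonimide), O=S(=O)(N(c1ccccc1)S(=O)(=O)C(F)(F)F)C(F)(F)F
Why: Conjugate hydride addition of the hindered borohydride to the enone, whose β-carbon C7 carries no substituent besides the ring and whose carbonyl is shielded by the quaternary C10, gives the C8–C9 enolate regiospecifically, and O-sulfonylation traps it as the enol triflate (reductive enol triflate formation).

**Step 8**
Reactants: 15 enol triflate
Product: 16 C8=C9 alkene
Conditions: Pd(OAc)2 (5 mol %), PPh3, Bu3N, HCO2H, DMF, 60 °C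
Reagents that add atoms: none
Why: Palladium-catalysed hydrogenolysis of the enol triflate with formate as hydride source (oxidative addition, decarboxylation of the formate, reductive elimination) replaces OTf by H and leaves the C8=C9 double bond in place.

**Step 9**
Reactants: 16 C8=C9 alkene
Product: 18 8α,9α-epoxide, via bromohydrin 17 (not isolated)
Conditions: NBS, THF/H2O, 0 °C; then K2CO3, MeOH, rt
Reagents that add atoms: water, O
Why: Hydroxybromination then base-mediated closure: the bromonium ion should form on the convex β face, water opens it anti at the tertiary C8 (Markovnikov) from the α face, and intramolecular SN2 displacement of the 9β-bromide by the 8α-alkoxide gives the α-epoxide, oxygen being placed on the face opposite to the one a peracid would attack.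

**Step 10**
Reactants: 19 (2E,6E)-farnesol
Product: 20 (2E,6E)-farnesal
Conditions: MnO2, CH2Cl2, rt
Reagents that add atoms: none
Why: Heterogeneous allylic oxidation with MnO2 stops at the enal and leaves the 2E geometry and the isolated alkenes untouched.

**Step 11**
Reactants: 20 (2E,6E)-farnesal
Product: 21 terminal tetraene
Conditions: Ph3PCH3Br, KOtBu, THF, 0 °C → rt
Reagents that add atoms: methyltriphenylphosphonium bromide, C[P+](c1ccccc1)(c1ccccc1)c1ccccc1.[Br-]
Why: Wittig methylenation of the enal with the non-stabilised ylide gives the terminal 1,3-diene without changing the trisubstituted alkene geometry.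

**Step 12**
Reactants: 21 terminal tetraene
Product: 23 (3E,7E)-homofarnesol, via alkyl-9-BBN 22 (not isolated)
Conditions: 9-BBN, THF, 0 °C → rt; then NaOH, H2O2, 0 °C
Reagents that add atoms: hydrogen peroxide, OO
Why: Hydroboration–oxidation: the bulky 9-BBN should add only to the monosubstituted terminal alkene of the diene with boron on the terminal carbon, and alkaline peroxide converts C–B into C–OH, a one-carbon homologation of farnesol that keeps all alkene geometries.

**Step 13**
Reactants: 23 (3E,7E)-homofarnesol
Product: 24 (3E,7E)-homofarnesyl bromide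
Conditions: CBr4, PPh3, CH2Cl2, 0 °C
Reagents that add atoms: carbon tetrabromide, BrC(Br)(Br)Br
Why: Appel bromination of the primary homoallylic alcohol (SN2 displacement of the alkoxyphosphonium ion by bromide) under neutral conditions.

**Step 14**
Reactants: 18 8α,9α-epoxide; 24 (3E,7E)-homofarnesyl bromide
Product: 26 coupled dioxolane carbinol, via homofarnesylmagnesium bromide 25 (not isolated)
Conditions: 24, Mg, THF, rt; then CuI (10 mol %), 18, THF, −30 → 0 °C; aq. NH4Cl
Reagents that add atoms: none
Why: Grignard reagent 25 transmetalates to an alkylcopper species that attacks C9 from the β face anti to the C9–O bond (SN2 opening through oxidative addition and reductive elimination at copper), and the magnesium alkoxide is protonated on work-up. The closest known reaction type is the copper-catalysed opening of 1-methylcyclohexene oxides by alkyl Grignard reagents at the secondary carbon. No ring is closed. C9 is set by inversion (chain β, trans to the oxygen) and C8 keeps the configuration installed in step 9, so the trans C8–OH/C9–C11 relationship follows from the mechanism and not from a facial bias. The step needs regioselectivity for C9 over C8: C8 is fully substituted and closed to SN2 attack, and the cis ring fusion lets ring B take the half-chair in which attack at C9 is axial (trans-diaxial opening, Fürst–Plattner rule) with the C10 methyl equatorial and only hydrogens at C5 and C7 syn-axial to the incoming chain. The dioxolane and the three trisubstituted alkenes of the chain are inert to the organometallic.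

**Step 15**
Reactants: 26 coupled dioxolane carbinol
Product: 27 IN0671
Conditions: PPTS (cat.), acetone/H2O, 55 °C
Reagents that add atoms: water, O
Why: Acid-catalysed hydrolysis of the dioxolane under weakly acidic conditions regenerates the C3 ketone without dehydrating the tertiary alcohol or protonating the trisubstituted alkenes.

**Compound list**
1 | (S)-(+)-carvone, (5S)-2-methyl-5-(prop-1-en-2-yl)cyclohex-2-en-1-one | O=C1C[C@@H](C(C)=C)CC=C1C | starting material
2 | lithium cross-conjugated α′-dienolate of 1 (O–C=CH next to the isopropenyl-bearing carbon) | [Li]OC1=C[C@@H](C(C)=C)CC=C1C | intermediate (not isolated)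
3 | (5S,6R)-2-methyl-6-(prop-2-en-1-yl)-5-(prop-1-en-2-yl)cyclohex-2-en-1-one (allyl trans to isopropenyl, major epimer) | O=C1[C@H](CC=C)[C@@H](C(C)=C)CC=C1C | intermediate
4 | lithium α′-dienolate of 3 | [Li]OC1=C(CC=C)[C@@H](C(C)=C)CC=C1C | intermediate (not isolated)
5 | (5R,6S)-2,6-dimethyl-6-(prop-2-en-1-yl)-5-(prop-1-en-2-yl)cyclohex-2-en-1-one (methyl trans, allyl cis to isopropenyl) | O=C1[C@@](C)(CC=C)[C@@H](C(C)=C)CC=C1C | intermediate
6 | B-alkyl bis(3-methylbutan-2-yl)borane from 5 (boron on the terminal carbon of the former allyl group) | O=C1[C@@](C)(CCCB(C(C)C(C)C)C(C)C(C)C)[C@@H](C(C)=C)CC=C1C | intermediate (not isolated)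
7 | (5R,6S)-6-(3-hydroxypropyl)-2,6-dimethyl-5-(prop-1-en-2-yl)cyclohex-2-en-1-one | O=C1[C@@](C)(CCCO)[C@@H](C(C)=C)CC=C1C | intermediate
8 | 3-[(1S,6R)-1,3-dimethyl-2-oxo-6-(prop-1-en-2-yl)cyclohex-3-en-1-yl]propanal | O=C1[C@@](C)(CCC=O)[C@@H](C(C)=C)CC=C1C | intermediate (not isolated)
9 | N–H aldimine of 8 | O=C1[C@@](C)(CCC=N)[C@@H](C(C)=C)CC=C1C | intermediate (not isolated)
10 | 3-[(1S,6R)-1,3-dimethyl-2-oxo-6-(prop-1-en-2-yl)cyclohex-3-en-1-yl]propanenitrile | O=C1[C@@](C)(CCC#N)[C@@H](C(C)=C)CC=C1C | intermediate
11 | C3 ketimine of 12 (3-imino-4,4,8,10-tetramethyl-cis-decal-7-en-9-one, 5β-H, 10β-CH3) | O=C1[C@@]2(C)CCC(=N)C(C)(C)[C@H]2CC=C1C | intermediate (not isolated)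
12 | 4,4,8,10-tetramethyl-cis-decal-7-ene-3,9-dione (5β-H, 10β-CH3) | O=C1[C@@]2(C)CCC(=O)C(C)(C)[C@H]2CC=C1C | intermediate
13 | 3,3-ethylenedioxy-4,4,8,10-tetramethyl-cis-decal-7-en-9-one (5β-H, 10β-CH3) | O=C1[C@@]2(C)CCC3(OCCO3)C(C)(C)[C@H]2CC=C1C | intermediate
14 | lithium 3,3-ethylenedioxy-4,4,8,10-tetramethyl-cis-decal-8-en-9-olate | CC1=C(O[Li])[C@@]2(C)CCC3(OCCO3)C(C)(C)[C@H]2CC1 | intermediate (not isolated)
15 | 3,3-ethylenedioxy-4,4,8,10-tetramethyl-cis-decal-8-en-9-yl trifluoromethanesulfonate (5β-H, 10β-CH3) | CC1=C(OS(=O)(=O)C(F)(F)F)[C@@]2(C)CCC3(OCCO3)C(C)(C)[C@H]2CC1 | intermediate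
16 | 3,3-ethylenedioxy-4,4,8,10-tetramethyl-cis-decal-8-ene (C8=C9; 5β-H, 10β-CH3) | CC1=C[C@@]2(C)CCC3(OCCO3)C(C)(C)[C@H]2CC1 | intermediate
17 | 9β-bromo-3,3-ethylenedioxy-4,4,8β,10β-tetramethyl-cis-decalin-8α-ol (5β-H) | Br[C@@H]1[C@@]2(C)CCC3(OCCO3)C(C)(C)[C@H]2CC[C@@]1(C)O | intermediate (not isolated)
18 | 8α,9α-epoxy-3,3-ethylenedioxy-4,4,8β,10β-tetramethyl-cis-decalin (5β-H) | O1[C@H]2[C@@]3(C)CCC4(OCCO4)C(C)(C)[C@H]3CC[C@@]12C | intermediate
19 | (2E,6E)-farnesol, (2E,6E)-3,7,11-trimethyldodeca-2,6,10-trien-1-ol | CC(C)=CCC/C(C)=C/CC/C(C)=C/CO | starting material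
20 | (2E,6E)-farnesal | CC(C)=CCC/C(C)=C/CC/C(C)=C/C=O | intermediate
21 | (3E,7E)-4,8,12-trimethyltrideca-1,3,7,11-tetraene | CC(C)=CCC/C(C)=C/CC/C(C)=C/C=C | intermediate
22 | 9-[(3E,7E)-4,8,12-trimethyltrideca-3,7,11-trien-1-yl]-9-borabicyclo[3.3.1]nonane | CC(C)=CCC/C(C)=C/CC/C(C)=C/CCB1C2CCCC1CCC2 | intermediate (not isolated)
23 | (3E,7E)-homofarnesol, (3E,7E)-4,8,12-trimethyltrideca-3,7,11-trien-1-ol | CC(C)=CCC/C(C)=C/CC/C(C)=C/CCO | intermediate
24 | (3E,7E)-1-bromo-4,8,12-trimethyltrideca-3,7,11-triene | CC(C)=CCC/C(C)=C/CC/C(C)=C/CCBr | intermediate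
25 | (3E,7E)-homofarnesylmagnesium bromide | CC(C)=CCC/C(C)=C/CC/C(C)=C/CC[Mg]Br | intermediate (not isolated)
26 | 3,3-ethylenedioxy-4,4,8β,10β-tetramethyl-9β-[(3E,7E)-4,8,12-trimethyltrideca-3,7,11-trien-1-yl]-cis-decalin-8α-ol (5β-H, 9α-H) | CC(C)=CCC/C(C)=C/CC/C(C)=C/CC[C@@H]1[C@@]2(C)CCC3(OCCO3)C(C)(C)[C@H]2CC[C@@]1(C)O | intermediate
27 | IN0671, (5S,8R,9R,10S)-8α-hydroxy-4,4,8β,10β-tetramethyl-9β-[(3E,7E)-4,8,12-trimethyltrideca-3,7,11-trien-1-yl]-cis-decalin-3-one (5β-H) | CC(C)=CCC/C(C)=C/CC/C(C)=C/CC[C@@H]1[C@@]2(C)CCC(=O)C(C)(C)[C@H]2CC[C@@]1(C)O | target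

**Step count**
Total: 15 steps. Longest linear sequence: 11 steps (steps 1–9, 14, 15); the side-chain branch is steps 10–13.

**Steps most likely to fail**

1. Step 14. Substitution at C9, next to the quaternary C10, may be slow, so that base-induced isomerisation of the epoxide to an allylic alcohol or halide-induced rearrangement takes over. Fallback from 18 back to 26: a smaller and more reactive sp2 nucleophile makes the C9–C11 bond, and the large fragments are joined one bond further out. Vinylmagnesium bromide with CuI should open 18 to 9β-vinyl carbinol F1. 9-BBN adds to the vinyl group to give alkylborane F2, which is coupled by B-alkyl Suzuki–Miyaura reaction (PdCl2(dppf), Cs2CO3, DMF/THF/H2O) with (1E,5E)-vinyl iodide F5 to give 26. F5 would come from commercial geranyl bromide (CC(C)=CCC/C(C)=C/CBr): alkylation of lithiated 1-(trimethylsilyl)propyne gives silyl enyne F3, K2CO3/MeOH gives terminal enyne F4, and methylalumination (AlMe3, Cp2ZrCl2 cat.) followed by iodine gives F5.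

2. Step 5. The tertiary radical may be reduced by the metal hydride (net hydrogenation of the isopropenyl group), or add to the enone of a second molecule, before the slower 6-exo closure onto the nitrile. Fallback from 10 back to 12: the radical is generated by halogen abstraction in a tin hydride chain, where the hydrogen donor is kept dilute. Markovnikov hydrobromination of the isopropenyl group (HBr, AcOH, 0 °C) gives tertiary bromide F6; slow addition of Bu3SnH with AIBN in benzene at 80 °C should give the same ketimine 11, and aqueous HCl gives 12.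

3. Step 9. The bromonium ion may form on the concave α face of the cis-decalin; the sequence would then end in the β-epoxide and, after step 14, in the C8,C9-bis-epimer. Fallback from 16 back to 18: direct oxygen transfer from a peracid (mCPBA, NaHCO3, CH2Cl2, 0 °C), which puts the oxygen on the face that the bromonium route attacks with bromine and so gives the opposite epoxide to that route; no new compound is involved.

**Further compounds**
F1 | step 14 | 3,3-ethylenedioxy-4,4,8β,10β-tetramethyl-9β-vinyl-cis-decalin-8α-ol (5β-H) | C=C[C@@H]1[C@@]2(C)CCC3(OCCO3)C(C)(C)[C@H]2CC[C@@]1(C)O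
F2 | step 14 | 9-BBN adduct of F1 (boron on the terminal carbon of the former vinyl group) | C1CCC2CCCC1B2CC[C@@H]1[C@@]2(C)CCC3(OCCO3)C(C)(C)[C@H]2CC[C@@]1(C)O
F3 | step 14 | (E)-(6,10-dimethylundeca-5,9-dien-1-yn-1-yl)trimethylsilane | CC(C)=CCC/C(C)=C/CCC#C[Si](C)(C)C
F4 | step 14 | (E)-6,10-dimethylundeca-5,9-dien-1-yne | CC(C)=CCC/C(C)=C/CCC#C
F5 | step 14 | (1E,5E)-1-iodo-2,6,10-trimethylundeca-1,5,9-triene | CC(C)=CCC/C(C)=C/CC/C(C)=C/I
F6 | step 5 | 3-[(1S,6S)-6-(2-bromopropan-2-yl)-1,3-dimethyl-2-oxocyclohex-3-en-1-yl]propanenitrile | O=C1[C@@](C)(CCC#N)[C@@H](C(C)(C)Br)CC=C1C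
F0 | step 9 | none | none
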